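**Retrosynthetic overview**
- The oxirane is made last, by hydroxyl-directed oxygen transfer to the Z-Δ8 alkene of a 7-hydroxy precursor.
- The butenolide comes from lactonisation of the C3 ester onto the C13 hydroxyl across a Z-C4=C12 alkene, itself made by Horner–Wadsworth–Emmons olefination with a D-erythronolactone-derived aldehyde (C12–C15).
- The nine-membered ring is closed at C11a–C4a, the ring bond of the presumed biogenesis, by conjugate addition of the C1 enolate to an alkylidene phosphonoacetate; the exocyclic methylene is already in place and an Evans auxiliary sits on C1.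
- The seco chain comes from a Z-Wittig union (C8=C9) of an (S)-linalool-derived aldehyde (C4a–C8, carrying C7) with an isoprenol-derived ylide (C9–C1), then Knoevenagel condensation at C4a.
- Ring order: carbocycle, then butenolide, then oxirane.

Atom labels (C1, C4a, C7 …) follow xenicane numbering: ring C4a–C5–C6–C7(C18)–C8–C9–C10–C11(=C19)–C11a; C1 on C11a; side chain C4(C3)=C12–C13–C14–C15 on C4a.
Assumption: (S)-(+)-linalool, (4R)-4-benzyl-1,3-oxazolidin-2-one and 2,3-O-isopropylidene-D-erythronolactone are bought as single enantiomers.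

**Route**

Step 1
Reactants: 1 3-methylbut-3-en-1-ol (isoprenol)
Product: 3 3-methylidenepentane-1,5-diol, via dilithio dianion 2 (not isolated)
Conditions: n-BuLi (2.2 equiv), TMEDA, hexane/Et2O, 0 °C to rt; then (CH2O)n, −78 °C to rt; H2O
Reagents that add atoms: formaldehyde (as paraformaldehyde), C=O
Why: Alkoxide-directed allylic lithiation of the methyl group gives the dianion, which is hydroxymethylated at carbon (dianion alkylation); no stereocenter is formed.

Step 2
Reactants: 3 3-methylidenepentane-1,5-diol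
Product: 4 5-bromo-3-methylidenepentan-1-ol
Conditions: CBr4 (0.6 equiv), PPh3 (0.6 equiv), CH2Cl2, 0 °C (diol in excess, recovered)
Reagents that add atoms: carbon tetrabromide, BrC(Br)(Br)Br
Why: Appel bromination; using the symmetric diol in excess keeps the substitution at the mono stage.

Step 3
Reactants: 4 5-bromo-3-methylidenepentan-1-ol
Product: 5 (5-hydroxy-3-methylidenepentyl)triphenylphosphonium bromide
Conditions: PPh3, MeCN, 80 °C
Reagents that add atoms: triphenylphosphine, c1ccc(cc1)P(c1ccccc1)c1ccccc1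
Why: SN2 quaternisation of the phosphine by the primary bromide gives the Wittig salt.

Step 4
Reactants: 6 (S)-(+)-linalool
Product: 7 triethyl{[(3S)-3,7-dimethylocta-1,6-dien-3-yl]oxy}silane
Conditions: TESOTf, 2,6-lutidine, CH2Cl2, −78 to 0 °C
Reagents that add atoms: triethylsilyl trifluoromethanesulfonate, CC[Si](CC)(CC)OS(=O)(=O)C(F)(F)F
Why: Silyl triflate/lutidine silylation protects the hindered tertiary allylic alcohol without ionisation; the C7 stereocenter (S) is taken unchanged from the chiral pool.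

Step 5
Reactants: 7 triethyl{[(3S)-3,7-dimethylocta-1,6-dien-3-yl]oxy}silane
Product: 9 (2S)-5,5-dimethoxy-2-methyl-2-[(triethylsilyl)oxy]pentanal, via dialdehyde 8 (not isolated)
Conditions: O3, CH2Cl2/MeOH, −78 °C; Me2S, −78 °C to rt; then PPTS (cat.), MeOH, 3 Å MS, 0 °C
Reagents that add atoms: ozone, [O-][O+]=O; methanol, CO
Why: Ozonolysis with reductive work-up cleaves both alkenes, and chemoselective acetalisation takes the unhindered C4a aldehyde far faster than the neopentyl α-silyloxy C8 aldehyde; C7 is quaternary and cannot epimerise.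

Step 6
Reactants: 5 (5-hydroxy-3-methylidenepentyl)triphenylphosphonium bromide; 9 (2S)-5,5-dimethoxy-2-methyl-2-[(triethylsilyl)oxy]pentanal
Product: 11 (5Z,7S)-10,10-dimethoxy-7-methyl-3-methylidene-7-[(triethylsilyl)oxy]dec-5-en-1-ol, via oxido ylide 10 (not isolated)
Conditions: 5, NaN(SiMe3)2 (2.1 equiv), THF, −78 to 0 °C; then 9, −78 °C to rt
Reagents that add atoms: none
Why: Lithium-free Wittig reaction of a non-stabilised ylide with an α-branched aldehyde is kinetically Z-selective and sets the Z-C8=C9 alkene.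

Step 7
Reactants: 11 (5Z,7S)-10,10-dimethoxy-7-methyl-3-methylidene-7-[(triethylsilyl)oxy]dec-5-en-1-ol; 12 trimethyl phosphonoacetate
Product: 14 methyl (6S,7Z)-2-(dimethoxyphosphoryl)-12-hydroxy-6-methyl-10-methylidene-6-[(triethylsilyl)oxy]dodeca-2,7-dienoate (2E/2Z mixture, mainly 2E), via hydroxy aldehyde 13 (not isolated)
Conditions: PPTS (cat.), acetone/H2O, 40 °C; then 12, piperidine (cat.), AcOH (cat.), toluene, 4 Å MS, 70 °C
Reagents that add atoms: none
Why: Mild acetal hydrolysis followed by Knoevenagel condensation of the unhindered aldehyde gives the doubly activated acceptor, and the silyl ether on the C7 oxygen blocks oxa-Michael closure.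

Step 8
Reactants: 14 methyl (6S,7Z)-2-(dimethoxyphosphoryl)-12-hydroxy-6-methyl-10-methylidene-6-[(triethylsilyl)oxy]dodeca-2,7-dienoate
Product: 15 (5Z,7S)-11-(dimethoxyphosphoryl)-12-methoxy-7-methyl-3-methylidene-12-oxo-7-[(triethylsilyl)oxy]dodeca-5,10-dienoic acid
Conditions: PhI(OAc)2, TEMPO (cat.), MeCN/H2O (pH 7), rt
Reagents that add atoms: water, O
Why: TEMPO/PhI(OAc)2 oxidation takes the primary alcohol through the aldehyde hydrate to the acid under near-neutral conditions that leave the β,γ-alkene out of conjugation.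

Step 9
Reactants: 15 (5Z,7S)-11-(dimethoxyphosphoryl)-12-methoxy-7-methyl-3-methylidene-12-oxo-7-[(triethylsilyl)oxy]dodeca-5,10-dienoic acid; 16 (4R)-4-benzyl-1,3-oxazolidin-2-one
Product: 17 methyl (6S,7Z)-12-[(4R)-4-benzyl-2-oxo-1,3-oxazolidin-3-yl]-2-(dimethoxyphosphoryl)-6-methyl-10-methylidene-12-oxo-6-[(triethylsilyl)oxy]dodeca-2,7-dienoate
Conditions: DCC, DMAP (cat.), CH2Cl2, 0 °C
Reagents that add atoms: none
Why: Carbodiimide/DMAP N-acylation (Steglich type) attaches the Evans auxiliary without a strong base that would enolise either terminus.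

Step 10
Reactants: 18 2,3-O-isopropylidene-D-erythronolactone
Product: 19 2-[(4R,5R)-5-(hydroxymethyl)-2,2-dimethyl-1,3-dioxolan-4-yl]propan-2-ol
Conditions: MeMgBr (3 equiv), THF, 0 °C; H2O
Reagents that add atoms: methylmagnesium bromide, C[Mg]Br
Why: Double Grignard addition to the lactone builds the C15 tertiary carbinol and frees the C12 alcohol; C13 and C14 come unchanged from the chiral pool.

Step 11
Reactants: 19 2-[(4R,5R)-5-(hydroxymethyl)-2,2-dimethyl-1,3-dioxolan-4-yl]propan-2-ol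
Product: 20 (4R,5R)-2,2-dimethyl-4-[(trimethylsilyloxy)methyl]-5-[2-(trimethylsilyloxy)propan-2-yl]-1,3-dioxolane
Conditions: TMSCl, imidazole, DMF, rt
Reagents that add atoms: chlorotrimethylsilane, C[Si](C)(C)Cl
Why: Standard silylation of both hydroxyls.

Step 12
Reactants: 20 (4R,5R)-2,2-dimethyl-4-[(trimethylsilyloxy)methyl]-5-[2-(trimethylsilyloxy)propan-2-yl]-1,3-dioxolane
Product: 22 (4S,5R)-2,2-dimethyl-5-[2-(trimethylsilyloxy)propan-2-yl]-1,3-dioxolane-4-carbaldehyde, via alkoxysulfonium chloride 21 (not isolated)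
Conditions: (COCl)2, DMSO, CH2Cl2, −78 to −30 °C; Et3N, −78 °C
Reagents that add atoms: none
Why: Swern conditions cleave and oxidise only the primary trimethylsilyl ether (direct Swern oxidation of primary silyl ethers), the tertiary silyl ether survives, and low temperature avoids epimerisation at C13.

Step 13
Reactants: 17 methyl (6S,7Z)-12-[(4R)-4-benzyl-2-oxo-1,3-oxazolidin-3-yl]-2-(dimethoxyphosphoryl)-6-methyl-10-methylidene-12-oxo-6-[(triethylsilyl)oxy]dodeca-2,7-dienoate; 22 (4S,5R)-2,2-dimethyl-5-[2-(trimethylsilyloxy)propan-2-yl]-1,3-dioxolane-4-carbaldehyde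
Product: 25 methyl (2Z)-2-[(1S,2R,5Z,7S)-2-{[(4R)-4-benzyl-2-oxo-1,3-oxazolidin-3-yl]carbonyl}-7-methyl-3-methylidene-7-[(triethylsilyl)oxy]cyclonon-5-en-1-yl]-3-{(4R,5R)-2,2-dimethyl-5-[2-(trimethylsilyloxy)propan-2-yl]-1,3-dioxolan-4-yl}prop-2-enoate, via potassium imide dienolate 23 (not isolated), via potassium phosphonate carbanion 24 (not isolated)
Conditions: KN(SiMe3)2 (1.05 equiv), THF (2 mM), −78 to −40 °C; then 18-crown-6, 22 (2 equiv), −78 to −20 °C
Reagents that add atoms: none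
Why: Proposed new method: the C11a–H, flanked by the imide carbonyl and the vinyl group, is the most acidic site, so the base gives the chelated (Z)-imide dienolate, whose α-carbon adds to C4a of the alkylidene phosphonoacetate (closure helped by the Z-alkene, two sp2 ring carbons, the quaternary C7 and potassium bridging both termini); the phosphonoacetate carbanion so formed, only at C4, then olefinates 22 with Z-selectivity (dimethyl phosphonate, crown-separated potassium); C11a (R) is set by attack anti to the benzyl group of the auxiliary and C4a (S) by the tether closing through the conformer with H4a anti to H11a; closest known chemistry: Evans imide-enolate Michael additions, α-selective reactions of imide dienolates and tandem Michael/Horner–Wadsworth–Emmons reactions of α-phosphonoacrylates.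

Step 14
Reactants: 25 (imide from step 13)
Product: 26 methyl (2Z)-3-{(4R,5R)-2,2-dimethyl-5-[2-(trimethylsilyloxy)propan-2-yl]-1,3-dioxolan-4-yl}-2-[(1S,2R,5Z,7S)-2-(hydroxymethyl)-7-methyl-3-methylidene-7-[(triethylsilyl)oxy]cyclonon-5-en-1-yl]prop-2-enoate
Conditions: LiBH4, H2O (1 equiv), Et2O/THF, 0 °C
Reagents that add atoms: none
Why: Reductive cleavage of the N-acyloxazolidinone gives the C1 primary alcohol and returns the auxiliary, while the hindered conjugated methyl ester reacts much more slowly.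

Step 15
Reactants: 26 (alcohol from step 14)
Product: 27 (5R)-5-[(1R)-1,2-dihydroxy-2-methylpropyl]-3-[(1S,2R,5Z,7S)-7-hydroxy-2-(hydroxymethyl)-7-methyl-3-methylidenecyclonon-5-en-1-yl]furan-2(5H)-one
Conditions: AcOH/H2O/THF (3:1:1), 45 °C
Reagents that add atoms: none
Why: Aqueous acid removes the acetonide and both silyl ethers, and the freed C13 hydroxyl, held cis to the ester on the Z-alkene, lactonises spontaneously to the butenolide (acid-mediated deprotection/lactonisation).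

Step 16
Reactants: 27 (butenolide tetraol from step 15)
Product: 28 CNP0411123.2, (5R)-5-[(1R)-1,2-dihydroxy-2-methylpropyl]-3-[(1R,2S,5S,6R,9R)-2-hydroxy-6-(hydroxymethyl)-2-methyl-7-methylidene-10-oxabicyclo[7.1.0]decan-5-yl]furan-2(5H)-one
Conditions: VO(acac)2 (5 mol %), t-BuOOH (1.1 equiv), CH2Cl2, 0 °C
Reagents that add atoms: tert-butyl hydroperoxide, CC(C)(C)OO
Why: Vanadium-catalysed hydroxyl-directed epoxidation of the medium-ring Z-allylic tertiary alcohol delivers oxygen to the alkene face syn to the C7 hydroxyl, setting C8 (R) and C9 (R) as the cis-epoxide; the homoallylic exocyclic alkene and the electron-poor butenolide react far more slowly.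

**Compound list**

1 | 3-methylbut-3-en-1-ol (isoprenol) | C=C(C)CCO | starting material
2 | dilithium salt of the isoprenol dianion (2-(2-oxidoethyl)allyl lithium) | [Li+].[Li+].[CH2-]C(=C)CC[O-] | intermediate (not isolated)
3 | 3-methylidenepentane-1,5-diol | OCCC(=C)CCO | intermediate
4 | 5-bromo-3-methylidenepentan-1-ol | OCCC(=C)CCBr | intermediate
5 | (5-hydroxy-3-methylidenepentyl)triphenylphosphonium bromide | OCCC(=C)CC[P+](c1ccccc1)(c1ccccc1)c1ccccc1.[Br-] | intermediate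
6 | (S)-(+)-linalool, (3S)-3,7-dimethylocta-1,6-dien-3-ol | C=C[C@@](C)(O)CCC=C(C)C | starting material
7 | triethyl{[(3S)-3,7-dimethylocta-1,6-dien-3-yl]oxy}silane | C=C[C@@](C)(O[Si](CC)(CC)CC)CCC=C(C)C | intermediate
8 | (2S)-2-methyl-2-[(triethylsilyl)oxy]pentanedial | O=C[C@@](C)(O[Si](CC)(CC)CC)CCC=O | intermediate (not isolated)
9 | (2S)-5,5-dimethoxy-2-methyl-2-[(triethylsilyl)oxy]pentanal | O=C[C@@](C)(O[Si](CC)(CC)CC)CCC(OC)OC | intermediate
10 | sodium 3-methylidene-5-(triphenyl-λ5-phosphanylidene)pentan-1-olate | [Na+].[O-]CCC(=C)CC=P(c1ccccc1)(c1ccccc1)c1ccccc1 | intermediate (not isolated)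
11 | (5Z,7S)-10,10-dimethoxy-7-methyl-3-methylidene-7-[(triethylsilyl)oxy]dec-5-en-1-ol | OCCC(=C)C/C=C\[C@@](C)(O[Si](CC)(CC)CC)CCC(OC)OC | intermediate
12 | trimethyl phosphonoacetate | COC(=O)CP(=O)(OC)OC | starting material
13 | (4S,5Z)-10-hydroxy-4-methyl-8-methylidene-4-[(triethylsilyl)oxy]dec-5-enal | OCCC(=C)C/C=C\[C@@](C)(O[Si](CC)(CC)CC)CCC=O | intermediate (not isolated)
14 | methyl (6S,7Z)-2-(dimethoxyphosphoryl)-12-hydroxy-6-methyl-10-methylidene-6-[(triethylsilyl)oxy]dodeca-2,7-dienoate (2E/2Z mixture) | OCCC(=C)C/C=C\[C@@](C)(O[Si](CC)(CC)CC)CCC=C(C(=O)OC)P(=O)(OC)OC | intermediate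
15 | (5Z,7S)-11-(dimethoxyphosphoryl)-12-methoxy-7-methyl-3-methylidene-12-oxo-7-[(triethylsilyl)oxy]dodeca-5,10-dienoic acid | OC(=O)CC(=C)C/C=C\[C@@](C)(O[Si](CC)(CC)CC)CCC=C(C(=O)OC)P(=O)(OC)OC | intermediate
16 | (4R)-4-benzyl-1,3-oxazolidin-2-one | O=C1N[C@H](Cc2ccccc2)CO1 | starting material
17 | methyl (6S,7Z)-12-[(4R)-4-benzyl-2-oxo-1,3-oxazolidin-3-yl]-2-(dimethoxyphosphoryl)-6-methyl-10-methylidene-12-oxo-6-[(triethylsilyl)oxy]dodeca-2,7-dienoate | O=C(CC(=C)C/C=C\[C@@](C)(O[Si](CC)(CC)CC)CCC=C(C(=O)OC)P(=O)(OC)OC)N1[C@H](Cc2ccccc2)COC1=O | intermediate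
18 | 2,3-O-isopropylidene-D-erythronolactone, (3aR,6aR)-2,2-dimethyldihydrofuro[3,4-d][1,3]dioxol-4(3aH)-one | CC1(C)O[C@@H]2COC(=O)[C@@H]2O1 | starting material
19 | 2-[(4R,5R)-5-(hydroxymethyl)-2,2-dimethyl-1,3-dioxolan-4-yl]propan-2-ol | CC1(C)O[C@H](CO)[C@H](C(C)(C)O)O1 | intermediate
20 | (4R,5R)-2,2-dimethyl-4-[(trimethylsilyloxy)methyl]-5-[2-(trimethylsilyloxy)propan-2-yl]-1,3-dioxolane | CC1(C)O[C@H](CO[Si](C)(C)C)[C@H](C(C)(C)O[Si](C)(C)C)O1 | intermediate
21 | ({(4R,5R)-2,2-dimethyl-5-[2-(trimethylsilyloxy)propan-2-yl]-1,3-dioxolan-4-yl}methoxy)dimethylsulfonium chloride | CC1(C)O[C@H](CO[S+](C)C)[C@H](C(C)(C)O[Si](C)(C)C)O1.[Cl-] | intermediate (not isolated)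
22 | (4S,5R)-2,2-dimethyl-5-[2-(trimethylsilyloxy)propan-2-yl]-1,3-dioxolane-4-carbaldehyde | CC1(C)O[C@H](C=O)[C@H](C(C)(C)O[Si](C)(C)C)O1 | intermediate
23 | potassium (Z)-dienolate of imide 17 (enolate C1=C11a, oxygen cis to C11) | [K+].[O-]/C(N1[C@H](Cc2ccccc2)COC1=O)=C\C(=C)C/C=C\[C@@](C)(O[Si](CC)(CC)CC)CCC=C(C(=O)OC)P(=O)(OC)OC | intermediate (not isolated)
24 | potassium salt of the carbanion of methyl 2-[(1S,2R,5Z,7S)-2-{[(4R)-4-benzyl-2-oxo-1,3-oxazolidin-3-yl]carbonyl}-7-methyl-3-methylidene-7-[(triethylsilyl)oxy]cyclonon-5-en-1-yl]-2-(dimethoxyphosphoryl)acetate | C=C1C/C=C\[C@@](C)(O[Si](CC)(CC)CC)CC[C@H]([C-](C(=O)OC)P(=O)(OC)OC)[C@H]1C(=O)N1[C@H](Cc2ccccc2)COC1=O.[K+] | intermediate (not isolated)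
25 | methyl (2Z)-2-[(1S,2R,5Z,7S)-2-{[(4R)-4-benzyl-2-oxo-1,3-oxazolidin-3-yl]carbonyl}-7-methyl-3-methylidene-7-[(triethylsilyl)oxy]cyclonon-5-en-1-yl]-3-{(4R,5R)-2,2-dimethyl-5-[2-(trimethylsilyloxy)propan-2-yl]-1,3-dioxolan-4-yl}prop-2-enoate | C=C1C/C=C\[C@@](C)(O[Si](CC)(CC)CC)CC[C@H](/C(C(=O)OC)=C/[C@H]2OC(C)(C)O[C@H]2C(C)(C)O[Si](C)(C)C)[C@H]1C(=O)N1[C@H](Cc2ccccc2)COC1=O | intermediate
26 | methyl (2Z)-3-{(4R,5R)-2,2-dimethyl-5-[2-(trimethylsilyloxy)propan-2-yl]-1,3-dioxolan-4-yl}-2-[(1S,2R,5Z,7S)-2-(hydroxymethyl)-7-methyl-3-methylidene-7-[(triethylsilyl)oxy]cyclonon-5-en-1-yl]prop-2-enoate | C=C1C/C=C\[C@@](C)(O[Si](CC)(CC)CC)CC[C@H](/C(C(=O)OC)=C/[C@H]2OC(C)(C)O[C@H]2C(C)(C)O[Si](C)(C)C)[C@H]1CO | intermediate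
27 | (5R)-5-[(1R)-1,2-dihydroxy-2-methylpropyl]-3-[(1S,2R,5Z,7S)-7-hydroxy-2-(hydroxymethyl)-7-methyl-3-methylidenecyclonon-5-en-1-yl]furan-2(5H)-one | C=C1C/C=C\[C@@](C)(O)CC[C@H](C2=C[C@H]([C@@H](O)C(C)(C)O)OC2=O)[C@H]1CO | intermediate
28 | CNP0411123.2, (5R)-5-[(1R)-1,2-dihydroxy-2-methylpropyl]-3-[(1R,2S,5S,6R,9R)-2-hydroxy-6-(hydroxymethyl)-2-methyl-7-methylidene-10-oxabicyclo[7.1.0]decan-5-yl]furan-2(5H)-one; xenicane descriptors 4aS,7S,8R,9R,11aR,13R,14R | C=C1C[C@H]2O[C@H]2[C@@](C)(O)CC[C@H](C2=C[C@H]([C@@H](O)C(C)(C)O)OC2=O)[C@H]1CO | target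

**Step count and risks**

Total steps: 16. Longest linear sequence: 11 (steps 1, 2, 3, 6, 7, 8, 9, 13, 14, 15, 16, from isoprenol).

The three steps most likely to fail:

Step 13 is the main risk. The nine-membered closure may lose to oligomers, to attack through C19, or give the wrong C4a epimer, and the hindered carbanion may olefinate slowly or with poor Z-selectivity. The fallback changes the activation mode to catalyst-controlled enamine chemistry on the aldehyde oxidation level and sets out from 14. Dess–Martin oxidation (NaHCO3, CH2Cl2) gives methyl (6S,7Z)-2-(dimethoxyphosphoryl)-6-methyl-10-methylidene-12-oxo-6-[(triethylsilyl)oxy]dodeca-2,7-dienoate F1. Slow addition of F1 to (R)-α,α-diphenylprolinol trimethylsilyl ether (0.3 equiv) and PhCO2H in CHCl3 closes the ring by intramolecular enamine Michael addition, and NaBH4/MeOH quench gives methyl 2-(dimethoxyphosphoryl)-2-[(1S,2R,5Z,7S)-2-(hydroxymethyl)-7-methyl-3-methylidene-7-[(triethylsilyl)oxy]cyclonon-5-en-1-yl]acetate F2. Z-selective Horner–Wadsworth–Emmons reaction of F2 with 22 (KN(SiMe3)2 2.1 equiv, 18-crown-6, THF, −78 °C) comes back to the route at 26.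

Step 5 can fail if the hindered aldehyde is also acetalised or the product is lost on handling. The fallback cleaves the two alkenes one after the other and sets out from 7. Ozone (1.0 equiv, CH2Cl2/pyridine, −78 °C; Me2S) cleaves only the electron-rich trisubstituted alkene to give (4S)-4-methyl-4-[(triethylsilyl)oxy]hex-5-enal F3. Acetalisation (HC(OMe)3, PPTS, MeOH) gives triethyl{[(3S)-6,6-dimethoxy-3-methylhex-1-en-3-yl]oxy}silane F4. Ozonolysis of the vinyl group of F4 (O3, CH2Cl2, −78 °C; PPh3) comes back to the route at 9.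

Step 15 can fail if the tertiary allylic C7 alcohol ionises in acid or the C1 hydroxyl competes in lactonisation. The fallback reorders the endgame so that no allylic alcohol meets acid, and sets out from 26. HF·pyridine (THF/pyridine, 0 °C) removes both silyl groups to give methyl (2Z)-3-[(4R,5R)-5-(2-hydroxypropan-2-yl)-2,2-dimethyl-1,3-dioxolan-4-yl]-2-[(1S,2R,5Z,7S)-7-hydroxy-2-(hydroxymethyl)-7-methyl-3-methylidenecyclonon-5-en-1-yl]prop-2-enoate F5. Directed epoxidation (VO(acac)2, t-BuOOH, CH2Cl2, 0 °C) gives methyl (2Z)-3-[(4R,5R)-5-(2-hydroxypropan-2-yl)-2,2-dimethyl-1,3-dioxolan-4-yl]-2-[(1R,2S,5S,6R,9R)-2-hydroxy-6-(hydroxymethyl)-2-methyl-7-methylidene-10-oxabicyclo[7.1.0]decan-5-yl]prop-2-enoate F6. Acetonide cleavage with lactonisation (Dowex 50W, H+ form, MeOH, rt) comes back to the route at 28.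

**Further compounds**

F1 | step 13 | methyl (6S,7Z)-2-(dimethoxyphosphoryl)-6-methyl-10-methylidene-12-oxo-6-[(triethylsilyl)oxy]dodeca-2,7-dienoate | O=CCC(=C)C/C=C\[C@@](C)(O[Si](CC)(CC)CC)CCC=C(C(=O)OC)P(=O)(OC)OC
F2 | step 13 | methyl 2-(dimethoxyphosphoryl)-2-[(1S,2R,5Z,7S)-2-(hydroxymethyl)-7-methyl-3-methylidene-7-[(triethylsilyl)oxy]cyclonon-5-en-1-yl]acetate | C=C1C/C=C\[C@@](C)(O[Si](CC)(CC)CC)CC[C@H](C(C(=O)OC)P(=O)(OC)OC)[C@H]1CO
F3 | step 5 | (4S)-4-methyl-4-[(triethylsilyl)oxy]hex-5-enal | C=C[C@@](C)(O[Si](CC)(CC)CC)CCC=O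
F4 | step 5 | triethyl{[(3S)-6,6-dimethoxy-3-methylhex-1-en-3-yl]oxy}silane | C=C[C@@](C)(O[Si](CC)(CC)CC)CCC(OC)OC
F5 | step 15 | methyl (2Z)-3-[(4R,5R)-5-(2-hydroxypropan-2-yl)-2,2-dimethyl-1,3-dioxolan-4-yl]-2-[(1S,2R,5Z,7S)-7-hydroxy-2-(hydroxymethyl)-7-methyl-3-methylidenecyclonon-5-en-1-yl]prop-2-enoate | C=C1C/C=C\[C@@](C)(O)CC[C@H](/C(C(=O)OC)=C/[C@H]2OC(C)(C)O[C@H]2C(C)(C)O)[C@H]1CO
F6 | step 15 | methyl (2Z)-3-[(4R,5R)-5-(2-hydroxypropan-2-yl)-2,2-dimethyl-1,3-dioxolan-4-yl]-2-[(1R,2S,5S,6R,9R)-2-hydroxy-6-(hydroxymethyl)-2-methyl-7-methylidene-10-oxabicyclo[7.1.0]decan-5-yl]prop-2-enoate | C=C1C[C@H]2O[C@H]2[C@@](C)(O)CC[C@H](/C(C(=O)OC)=C/[C@H]2OC(C)(C)O[C@H]2C(C)(C)O)[C@H]1CO
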